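**Strategy.** Rings: A/E, the 3,5-dihydroxyphenoxy groups; B, the pentaoxygenated dioxin arene; C, the central arene; D, the outer furan arene. The plan makes the 1,4-dioxin ring from a five-membered 1,3-dioxole. Ring-B carbon C-10a (eckol numbering), which carries one dioxin oxygen, is para to the C-3 hydroxyl, so it can be the spiro-ketal carbon of a p-quinone monoketal holding both catechol oxygens of ring C. Acid then moves one oxygen to the neighbouring ring-B CH (C-4a), expanding dioxole to dioxin and aromatising ring B in one operation; a para-formyl group on ring C decides which oxygen moves and is later exchanged for the furan oxygen. The precursor is a spiro[benzodioxole-cyclohexadienone]. Dibenzofuran and ring E follow.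

Key step: step 5

Remark: the target is achiral; spiroketal 8 is a racemate whose only stereocentre is destroyed in step 5; compounds 1, 2, 7, 13 and 18 are taken as purchased.

Step 1
Reactants: 1 2-bromo-4,5-dimethoxybenzaldehyde; 2 3,5-dimethoxyphenol
Product: 3 2-(3,5-dimethoxyphenoxy)-4,5-dimethoxybenzaldehyde
Conditions: CuI (10 mol %), N,N-dimethylglycine·HCl (30 mol %), Cs2CO3, dioxane, 90 °C
Reagents that add atoms: none
Why: Ullmann-type diaryl ether synthesis; the ortho-formyl group activates the C–Br bond toward copper and the phenol is unhindered.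

Step 2
Reactants: 3 2-(3,5-dimethoxyphenoxy)-4,5-dimethoxybenzaldehyde
Product: 5 2-(3,5-dimethoxyphenoxy)-4,5-dimethoxyphenol, via aryl formate 4 (not isolated)
Conditions: mCPBA, CH2Cl2, 0 °C → rt; then K2CO3 (cat.), MeOH, rt
Reagents that add atoms: mCPBA, OOC(=O)c1cccc(Cl)c1
Why: Baeyer–Villiger (Dakin-type) oxidation: the electron-rich aryl group migrates in the Criegee adduct to give the formate, which methanolysis cleaves to the phenol.

Step 3
Reactants: 5 2-(3,5-dimethoxyphenoxy)-4,5-dimethoxyphenol
Product: 6 2-(3,5-dimethoxyphenoxy)-4,4,5-trimethoxycyclohexa-2,5-dien-1-one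
Conditions: PhI(OAc)2, MeOH, 0 °C
Reagents that add atoms: methanol, CO
Why: Hypervalent-iodine oxidative dearomatisation of a p-methoxyphenol; methanol traps the phenoxenium-type intermediate at the para carbon to give the p-quinone monoketal.

Step 4
Reactants: 6 2-(3,5-dimethoxyphenoxy)-4,4,5-trimethoxycyclohexa-2,5-dien-1-one; 7 3,4-dihydroxy-5-methoxybenzaldehyde (5-hydroxyvanillin)
Product: 8 (rac)-5′-(3,5-dimethoxyphenoxy)-2′,7-dimethoxy-4′-oxospiro[1,3-benzodioxole-2,1′-cyclohexa-2′,5′-diene]-5-carbaldehyde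
Conditions: PPTS (10 mol %), 1,2-dichloroethane, 5 Å MS, 50 °C
Reagents that add atoms: none
Why: Acid-catalysed transketalisation of a dimethyl ketal with a catechol (as in benzodioxole formation from 2,2-dimethoxypropane), driven by removal of methanol on sieves; both catechol oxygens end on the same carbon, so no regiochemistry arises and the spiro centre forms as a racemate.

Step 5
Reactants: 8 (rac)-5′-(3,5-dimethoxyphenoxy)-2′,7-dimethoxy-4′-oxospiro[1,3-benzodioxole-2,1′-cyclohexa-2′,5′-diene]-5-carbaldehyde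
Product: 9 4-(3,5-dimethoxyphenoxy)-3-hydroxy-1,6-dimethoxydibenzo[b,e][1,4]dioxine-8-carbaldehyde
Conditions: TfOH (10 mol %), CH2Cl2/HFIP 4:1, 0.01 M, −20 → 0 °C
Reagents that add atoms: none
Why: Proposed new method: catalytic acid activates the cross-conjugated dienone/ketal so that the spiro C1′–O bond to the better nucleofuge ionises; the resulting aryloxy-stabilised oxocarbenium is re-captured by the tethered phenol oxygen at the adjacent enone β-carbon C6′, and loss of H+ from C6′ aromatises ring B, a net 1,2-oxygen shift. The closest known reactions are the acid-catalysed dienone–phenol rearrangement, the 1,2-acyloxy shift of quinol acetates and the acid-promoted substitution chemistry of quinone monoketals; the migration of a ketal oxygen of a spiro-benzodioxole is the new element. The six-membered 1,4-dioxin ring closes by a 6-endo-trig attack of oxygen on C6′ while the five-membered dioxole opens, so the ring gains the one ring-B carbon C6′. No stereocentre is created and the racemic spiro centre of 8 is destroyed. The step needs O1 (on C7a, para to the formyl group) to be the oxygen that moves: it is the better leaving phenoxide and the poorer donor, whereas O3 (meta to CHO) is the better π-donor and should stay to stabilise the oxocarbenium; movement toward C2′ is unproductive because that carbon carries OMe and no hydrogen to lose. High dilution in weakly nucleophilic HFIP should suppress intermolecular capture of the cation by the electron-rich ring A.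

Step 6
Reactants: 9 4-(3,5-dimethoxyphenoxy)-3-hydroxy-1,6-dimethoxydibenzo[b,e][1,4]dioxine-8-carbaldehyde
Product: 10 4-(3,5-dimethoxyphenoxy)-1,3,6-trimethoxydibenzo[b,e][1,4]dioxine-8-carbaldehyde
Conditions: MeI, K2CO3, DMF, rt
Reagents that add atoms: iodomethane, CI
Why: Williamson O-methylation caps the phenol released in step 5, so that each later Ullmann coupling meets a single free OH.

Step 7
Reactants: 10 4-(3,5-dimethoxyphenoxy)-1,3,6-trimethoxydibenzo[b,e][1,4]dioxine-8-carbaldehyde
Product: 12 4-(3,5-dimethoxyphenoxy)-1,3,6-trimethoxydibenzo[b,e][1,4]dioxin-8-ol (penta-O-methyleckol with free 8-OH), via aryl formate 11 (not isolated)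
Conditions: mCPBA, CH2Cl2, 0 °C → rt; then K2CO3 (cat.), MeOH, rt
Reagents that add atoms: mCPBA, OOC(=O)c1cccc(Cl)c1
Why: Baeyer–Villiger oxidation of a syringaldehyde-type (3,5-dioxygenated 4-aryloxy) benzaldehyde with aryl migration, then methanolysis of the formate; this exchanges the directing formyl group for the future furan oxygen.

Step 8
Reactants: 12 4-(3,5-dimethoxyphenoxy)-1,3,6-trimethoxydibenzo[b,e][1,4]dioxin-8-ol; 13 2-bromo-4,6-dimethoxybenzaldehyde
Product: 14 2-{[4-(3,5-dimethoxyphenoxy)-1,3,6-trimethoxydibenzo[b,e][1,4]dioxin-8-yl]oxy}-4,6-dimethoxybenzaldehyde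
Conditions: CuI (10 mol %), N,N-dimethylglycine·HCl (30 mol %), Cs2CO3, dioxane, 90 °C
Reagents that add atoms: none
Why: Ullmann diaryl ether synthesis between the only free, unhindered phenol and an ortho-formyl-activated aryl bromide.

Step 9
Reactants: 14 2-{[4-(3,5-dimethoxyphenoxy)-1,3,6-trimethoxydibenzo[b,e][1,4]dioxin-8-yl]oxy}-4,6-dimethoxybenzaldehyde
Product: 15 dibenzofuran aldehyde (14 with the furan ring closed between C-9 of the dioxin core and C-3 of the formylaryl ring; CHO ortho to the furan oxygen)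
Conditions: Pd(OAc)2 (10 mol %), K2CO3 (10 mol %), PivOH, air, 110 °C
Reagents that add atoms: none
Why: Pd(II)-catalysed intramolecular oxidative biaryl coupling (twofold C–H activation, air as oxidant) of a diaryl ether to a dibenzofuran; the formyl ring has one ortho C–H only, and on ring C the C–H para to OMe and flanked by the tied-back dioxin oxygen should be palladated in preference to the OMe-flanked one.

Step 10
Reactants: 15 dibenzofuran aldehyde
Product: 17 dibenzofuran phenol (15 with OH in place of CHO; octa-O-methyl-phlorofucofuroeckol A lacking ring E), via aryl formate 16 (not isolated)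
Conditions: mCPBA, CH2Cl2, 0 °C → rt; then K2CO3 (cat.), MeOH, rt
Reagents that add atoms: mCPBA, OOC(=O)c1cccc(Cl)c1
Why: Baeyer–Villiger oxidation of a 2,4,6-trioxygenated benzaldehyde, for which aryl migration is strongly favoured, then methanolysis of the formate.

Step 11
Reactants: 17 dibenzofuran phenol; 18 1-bromo-3,5-dimethoxybenzene
Product: 19 nona-O-methylphlorofucofuroeckol A
Conditions: CuI (10 mol %), picolinic acid (20 mol %), K3PO4, DMSO, 100 °C
Reagents that add atoms: none
Why: Ullmann coupling under Cu/picolinic acid conditions suited to ortho,ortho′-disubstituted phenols installs ring E.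

Step 12
Reactants: 19 nona-O-methylphlorofucofuroeckol A
Product: 20 phlorofucofuroeckol A
Conditions: BBr3 (excess), CH2Cl2, −78 °C → rt; then degassed MeOH/H2O
Reagents that add atoms: none
Why: Lewis-acid ether cleavage with BBr3 removes all nine methyl groups by bromide attack on the boron-complexed methyl ethers, while the diaryl ether, dioxin and furan C–O bonds should be inert.

**Compound list**

1 | 2-bromo-4,5-dimethoxybenzaldehyde | O=Cc1cc(OC)c(OC)cc1Br | starting material
2 | 3,5-dimethoxyphenol | COc1cc(O)cc(OC)c1 | starting material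
3 | 2-(3,5-dimethoxyphenoxy)-4,5-dimethoxybenzaldehyde | O=Cc1cc(OC)c(OC)cc1Oc1cc(OC)cc(OC)c1 | intermediate
4 | 2-(3,5-dimethoxyphenoxy)-4,5-dimethoxyphenyl formate | O=COc1cc(OC)c(OC)cc1Oc1cc(OC)cc(OC)c1 | intermediate (not isolated)
5 | 2-(3,5-dimethoxyphenoxy)-4,5-dimethoxyphenol | Oc1cc(OC)c(OC)cc1Oc1cc(OC)cc(OC)c1 | intermediate
6 | 2-(3,5-dimethoxyphenoxy)-4,4,5-trimethoxycyclohexa-2,5-dien-1-one | O=C1C=C(OC)C(OC)(OC)C=C1Oc1cc(OC)cc(OC)c1 | intermediate
7 | 3,4-dihydroxy-5-methoxybenzaldehyde | O=Cc1cc(O)c(O)c(OC)c1 | starting material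
8 | (rac)-5′-(3,5-dimethoxyphenoxy)-2′,7-dimethoxy-4′-oxospiro[1,3-benzodioxole-2,1′-cyclohexa-2′,5′-diene]-5-carbaldehyde (racemate, spiro centre unspecified) | O=C1C=C(OC)C2(Oc3cc(C=O)cc(OC)c3O2)C=C1Oc1cc(OC)cc(OC)c1 | intermediate
9 | 4-(3,5-dimethoxyphenoxy)-3-hydroxy-1,6-dimethoxydibenzo[b,e][1,4]dioxine-8-carbaldehyde | Oc1cc(OC)c2Oc3cc(C=O)cc(OC)c3Oc2c1Oc1cc(OC)cc(OC)c1 | intermediate
10 | 4-(3,5-dimethoxyphenoxy)-1,3,6-trimethoxydibenzo[b,e][1,4]dioxine-8-carbaldehyde | COc1cc(OC)c2Oc3cc(C=O)cc(OC)c3Oc2c1Oc1cc(OC)cc(OC)c1 | intermediate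
11 | 4-(3,5-dimethoxyphenoxy)-1,3,6-trimethoxydibenzo[b,e][1,4]dioxin-8-yl formate | COc1cc(OC)c2Oc3cc(OC=O)cc(OC)c3Oc2c1Oc1cc(OC)cc(OC)c1 | intermediate (not isolated)
12 | 4-(3,5-dimethoxyphenoxy)-1,3,6-trimethoxydibenzo[b,e][1,4]dioxin-8-ol | COc1cc(OC)c2Oc3cc(O)cc(OC)c3Oc2c1Oc1cc(OC)cc(OC)c1 | intermediate
13 | 2-bromo-4,6-dimethoxybenzaldehyde | O=Cc1c(Br)cc(OC)cc1OC | starting material
14 | 2-{[4-(3,5-dimethoxyphenoxy)-1,3,6-trimethoxydibenzo[b,e][1,4]dioxin-8-yl]oxy}-4,6-dimethoxybenzaldehyde | COc1cc(OC)c2Oc3cc(Oc4cc(OC)cc(OC)c4C=O)cc(OC)c3Oc2c1Oc1cc(OC)cc(OC)c1 | intermediate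
15 | dibenzofuran aldehyde (benzofuro-fused dibenzodioxin; CHO ortho to the furan oxygen on ring D) | COc1cc(OC)c2Oc3c4c5c(OC)cc(OC)c(C=O)c5oc4cc(OC)c3Oc2c1Oc1cc(OC)cc(OC)c1 | intermediate
16 | formate of dibenzofuran phenol 17 | COc1cc(OC)c2Oc3c4c5c(OC)cc(OC)c(OC=O)c5oc4cc(OC)c3Oc2c1Oc1cc(OC)cc(OC)c1 | intermediate (not isolated)
17 | dibenzofuran phenol (OH ortho to the furan oxygen on ring D) | COc1cc(OC)c2Oc3c4c5c(OC)cc(OC)c(O)c5oc4cc(OC)c3Oc2c1Oc1cc(OC)cc(OC)c1 | intermediate
18 | 1-bromo-3,5-dimethoxybenzene | COc1cc(Br)cc(OC)c1 | starting material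
19 | nona-O-methylphlorofucofuroeckol A | COc1cc(OC)c2Oc3c4c5c(OC)cc(OC)c(Oc6cc(OC)cc(OC)c6)c5oc4cc(OC)c3Oc2c1Oc1cc(OC)cc(OC)c1 | intermediate
20 | phlorofucofuroeckol A | Oc1cc(O)cc(Oc2c(O)cc(O)c3c2Oc2c(O)cc4oc5c(Oc6cc(O)cc(O)c6)c(O)cc(O)c5c4c2O3)c1 | target

**Step count and risks**

Total steps: 12. Longest linear sequence: 12 steps (1 → 20; compounds 2, 7, 13 and 18 enter as purchased partners).

Steps most likely to fail:

1. Step 5 (proposed new method). The wrong spiro C–O bond may ionise, so that the meta-formyl oxygen moves and ring C ends up turned round in the dioxin. The ionised ketal may also fragment to quinone and catechol, or be captured intermolecularly, before it re-closes. The fallback uses known reactions only, sets out from 7 and comes back at 14. Commercial 2-fluoro-4,6-dimethoxybenzaldehyde F1 is brominated (NBS, MeCN) para to its 6-methoxy group to 3-bromo-2-fluoro-4,6-dimethoxybenzaldehyde F2. SNAr of 7 (1 equiv K2CO3, DMF) on the fluoride of F2, in which the 4-OH para to the formyl group ionises first, should give 3-bromo-2-(4-formyl-2-hydroxy-6-methoxyphenoxy)-4,6-dimethoxybenzaldehyde F3. Intramolecular Ullmann etherification (CuI, N,N-dimethylglycine, Cs2CO3) of the remaining OH onto the aryl bromide then closes the dioxin ring directly in its final size, giving 1,3,6-trimethoxydibenzo[b,e][1,4]dioxine-4,8-dicarbaldehyde F4. Double Baeyer–Villiger oxidation (mCPBA) gives bis-formate F5, and methanolysis gives 1,3,6-trimethoxydibenzo[b,e][1,4]dioxine-4,8-diol F6. Ullmann coupling of its unhindered 8-OH with 13 gives mono-ether F7, and Ullmann coupling of the remaining hindered 4-OH with 18 (Cu/picolinic acid, K3PO4) gives 14.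

2. Step 4. The ketal exchange may stall at the open mixed ketal, or the ionised monoketal may be diverted by arylation next to the carbonyl or by premature rearrangement under protic acid. The fallback sets out from 7 (with 6) and comes back at 8. Compound 7 is silylated (TMSCl, Et3N) to 3-methoxy-4,5-bis(trimethylsilyloxy)benzaldehyde F8, which is combined with 6 under Noyori conditions (TMSOTf cat., CH2Cl2, −78 °C, pyridine quench). Silyl transfer to the departing methoxy groups replaces the reversible protic equilibrium by an irreversible, aprotic, low-temperature ketalisation.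

3. Step 9. Palladation may occur at the methoxy-flanked C–H of ring C (poor site selectivity), or the electron-rich aldehyde may degrade oxidatively under aerobic Pd(II). The fallback sets out from 12 and comes back at 15. SNAr of 12 (K2CO3, DMF) on F2 (made from F1 as above) gives bromo diaryl ether F9. Pd(0)-catalysed intramolecular direct arylation (Pd(OAc)2, PCy3·HBF4, K2CO3, PivOH cat., DMA, 110 °C) then closes the furan from the aryl bromide without an external oxidant, through a concerted metalation–deprotonation that favours the more acidic C–H next to the ring oxygen.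

Further compounds
F1 | step 5 | 2-fluoro-4,6-dimethoxybenzaldehyde (purchased) | O=Cc1c(F)cc(OC)cc1OC
F2 | step 5 | 3-bromo-2-fluoro-4,6-dimethoxybenzaldehyde | O=Cc1c(F)c(Br)c(OC)cc1OC
F3 | step 5 | 3-bromo-2-(4-formyl-2-hydroxy-6-methoxyphenoxy)-4,6-dimethoxybenzaldehyde | O=Cc1cc(O)c(Oc2c(Br)c(OC)cc(OC)c2C=O)c(OC)c1
F4 | step 5 | 1,3,6-trimethoxydibenzo[b,e][1,4]dioxine-4,8-dicarbaldehyde | O=Cc1cc2Oc3c(OC)cc(OC)c(C=O)c3Oc2c(OC)c1
F5 | step 5 | 1,3,6-trimethoxydibenzo[b,e][1,4]dioxine-4,8-diyl diformate (not isolated) | O=COc1cc2Oc3c(OC)cc(OC)c(OC=O)c3Oc2c(OC)c1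
F6 | step 5 | 1,3,6-trimethoxydibenzo[b,e][1,4]dioxine-4,8-diol | Oc1cc2Oc3c(OC)cc(OC)c(O)c3Oc2c(OC)c1
F7 | step 5 | 2-[(4-hydroxy-1,3,6-trimethoxydibenzo[b,e][1,4]dioxin-8-yl)oxy]-4,6-dimethoxybenzaldehyde | O=Cc1c(OC)cc(OC)cc1Oc1cc2Oc3c(OC)cc(OC)c(O)c3Oc2c(OC)c1
F8 | step 4 | 3-methoxy-4,5-bis(trimethylsilyloxy)benzaldehyde | O=Cc1cc(O[Si](C)(C)C)c(O[Si](C)(C)C)c(OC)c1
F9 | step 9 | 3-bromo-2-{[4-(3,5-dimethoxyphenoxy)-1,3,6-trimethoxydibenzo[b,e][1,4]dioxin-8-yl]oxy}-4,6-dimethoxybenzaldehyde | COc1cc(OC)c2Oc3cc(Oc4c(Br)c(OC)cc(OC)c4C=O)cc(OC)c3Oc2c1Oc1cc(OC)cc(OC)c1
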